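**Retrosynthetic overview**

1. Dihydroptychantol A ⇐ BBr3 cleavage of its di-O-methyl ether ⇐ deoxygenation of an 18-membered cyclophane ketone whose C=O is the C–D bridge carbon bonded to ring C.
2. Key disconnection: the diaryl ether between the ring-B oxygen (ortho to the ring-B OH) and C4 of the para-phenylene ring C. It is closed last by intramolecular SNAr of a ring-B phenol on a 4-fluorophenyl ketone. The 18-membered ring is the only ring formed; all four benzene rings are bought.
3. Enabling feature: on ring C the ether carbon is para to the benzylic carbon of the C–D ethano bridge. Carrying that carbon as C=O (deoxybenzoin level) activates exactly the carbon to be etherified, and the C=O is erased afterwards as CH2. Ring A is treated the same way: its ether carbon is ortho to its own bridge carbon, which is carried as CHO for the first SNAr.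
4. Seco ketone ⇐ hydrogenation ⇐ Pd α-arylation of 4'-fluoroacetophenone by a ring-D aryl bromide (C–D bridge and activator in one C–C bond) ⇐ Wittig olefination (A–B bridge) ⇐ SNAr of 3-bromophenol on 2-fluoro-5-methoxybenzaldehyde (A–O–D ether).

Key step: step 6

Remark on the chemistry: the target has no stereogenic centre and is treated as achiral (freely interconverting cyclophane conformers), so no step has to control configuration; the stilbenes 7 and 9 are carried as E/Z mixtures that converge in step 5.

**Route**

Step 1
Reactants: 1 2-fluoro-5-methoxybenzaldehyde; 2 3-bromophenol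
Product: 3 2-(3-bromophenoxy)-5-methoxybenzaldehyde
Conditions: K2CO3, DMAc, 150 °C
Reagents that add atoms: none
Why: Nucleophilic aromatic substitution (SNAr) in which the ortho-formyl group stabilises the Meisenheimer complex at C2 of 1 and fluoride leaves, while the aryl bromide of 2 is inert in the absence of a metal catalyst.

Step 2
Reactants: 4 [3-(benzyloxy)-4-methoxyphenyl]methanol
Product: 5 {[3-(benzyloxy)-4-methoxyphenyl]methyl}triphenylphosphonium bromide
Conditions: Ph3P·HBr, MeCN, reflux
Reagents that add atoms: triphenylphosphine hydrobromide, [Br-].c1ccc(cc1)[PH+](c1ccccc1)c1ccccc1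
Why: Direct phosphonium salt formation from an electron-rich benzylic alcohol (acid-promoted substitution through the p-methoxy-stabilised benzylic cation), which the benzyl aryl ether should tolerate.

Step 3
Reactants: 5 {[3-(benzyloxy)-4-methoxyphenyl]methyl}triphenylphosphonium bromide; 3 2-(3-bromophenoxy)-5-methoxybenzaldehyde
Product: 7 2-(benzyloxy)-4-{2-[2-(3-bromophenoxy)-5-methoxyphenyl]ethenyl}-1-methoxybenzene (E/Z mixture), via phosphorus ylide 6 (not isolated)
Conditions: KOtBu, THF, 0 °C; then 3, 0 °C → rt
Reagents that add atoms: none
Why: Wittig olefination of a semistabilised benzylic ylide with an aromatic aldehyde; the expected E/Z mixture is of no consequence because the double bond is saturated in step 5, and the aryl bromide and the ethers are inert to the ylide.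

Step 4
Reactants: 7 2-(benzyloxy)-4-{2-[2-(3-bromophenoxy)-5-methoxyphenyl]ethenyl}-1-methoxybenzene (E/Z mixture); 8 1-(4-fluorophenyl)ethan-1-one (4'-fluoroacetophenone, 1.5 equiv)
Product: 9 2-{3-[2-{2-[3-(benzyloxy)-4-methoxyphenyl]ethenyl}-4-methoxyphenoxy]phenyl}-1-(4-fluorophenyl)ethan-1-one (E/Z mixture)
Conditions: Pd2(dba)3 (cat.), Xantphos (cat.), K3PO4, toluene, 80 °C
Reagents that add atoms: none
Why: Palladium-catalysed α-arylation of a methyl ketone enolate with an aryl bromide (Buchwald–Hartwig type); monoarylation is favoured because the more hindered, more stabilised enolate of the product couples more slowly, and the C–F bond and the stilbene should not react with the Pd/Xantphos catalyst in toluene.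

Step 5
Reactants: 9 2-{3-[2-{2-[3-(benzyloxy)-4-methoxyphenyl]ethenyl}-4-methoxyphenoxy]phenyl}-1-(4-fluorophenyl)ethan-1-one (E/Z mixture)
Product: 10 1-(4-fluorophenyl)-2-{3-[2-{2-(3-hydroxy-4-methoxyphenyl)ethyl}-4-methoxyphenoxy]phenyl}ethan-1-one
Conditions: H2 (1 atm), 10% Pd/C, EtOAc, rt, monitored and stopped at full conversion
Reagents that add atoms: none
Why: Heterogeneous catalytic hydrogenation should saturate the stilbene and hydrogenolyse the benzyl aryl ether in one operation, while in neutral ethyl acetate at 1 atm the aryl ketone and the C–F bond are expected to survive.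

Step 6
Reactants: 10 1-(4-fluorophenyl)-2-{3-[2-{2-(3-hydroxy-4-methoxyphenyl)ethyl}-4-methoxyphenoxy]phenyl}ethan-1-one
Product: 11 di-O-methyl oxo-dihydroptychantol A (18-membered cyclophane; C=O at the C–D bridge carbon bonded to ring C)
Conditions: Cs2CO3 (3 equiv), degassed DMF, 90 °C, slow addition of 10 (final 2 mM), Ar
Reagents that add atoms: none
Why: Cs2CO3 deprotonates the only free phenol (C3–OH of ring B), and the phenoxide adds to the fluorine-bearing C4 of ring C to give a Meisenheimer complex whose charge is delocalised into the para bridge carbonyl; loss of fluoride then forms the O–C(aryl) bond (addition–elimination SNAr). The closest known reaction type is the etherification of 4-fluoroaryl ketones by phenoxides, the bond-forming reaction of aryl ether ketone chemistry including its macrocyclic oligomers, together with the SNAr macrocyclisations used for diaryl ether cyclophanes. The 18-membered ring is closed by end-to-end macrocyclisation (intramolecular O-arylation) under high dilution, and no other ring is formed. No stereocentre is created. The step needs cyclisation to win over oligomerisation, which slow addition into dilute Cs2CO3/DMF should secure, and it needs the right oxygen, which is secured because the ring-B C4 oxygen and the ring-A oxygen are methyl ethers. It also needs O-arylation despite the acidic ArCH2C(=O) unit, which is secured because that enolate cannot reach its own ring C and only masks the activation reversibly, while intermolecular C-arylation is suppressed by dilution.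

Step 7
Reactants: 11 di-O-methyl oxo-dihydroptychantol A
Product: 12 dihydroptychantol A di-O-methyl ether
Conditions: Et3SiH (6 equiv), TFA, CH2Cl2, 0 °C → rt
Reagents that add atoms: none
Why: Ionic hydrogenation, in which protonation of the aryl ketone, hydride transfer from the silane, ionisation to a benzylic cation stabilised by the para-aryloxy group now on ring C and a second hydride transfer give the methylene; diaryl and methyl ethers are stable to TFA, and any stilbene formed by elimination should be reduced under the same conditions.

Step 8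
Reactants: 12 dihydroptychantol A di-O-methyl ether
Product: 13 dihydroptychantol A
Conditions: BBr3 (6 equiv), CH2Cl2, −78 °C → rt; then H2O
Reagents that add atoms: none
Why: Lewis-acid cleavage of both aryl methyl ethers (BBr3 demethylation) by bromide attack on the O-methyl carbon of the boron-complexed ether; the diaryl ether C–O bonds offer no sp3 carbon for this attack and should remain intact.

**Compound list**

1 | 2-fluoro-5-methoxybenzaldehyde | COc1ccc(F)c(C=O)c1 | starting material
2 | 3-bromophenol | Oc1cccc(Br)c1 | starting material
3 | 2-(3-bromophenoxy)-5-methoxybenzaldehyde | COc1ccc(Oc2cccc(Br)c2)c(C=O)c1 | intermediate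
4 | [3-(benzyloxy)-4-methoxyphenyl]methanol | COc1ccc(CO)cc1OCc1ccccc1 | starting material
5 | {[3-(benzyloxy)-4-methoxyphenyl]methyl}triphenylphosphonium bromide | COc1ccc(C[P+](c2ccccc2)(c2ccccc2)c2ccccc2)cc1OCc1ccccc1.[Br-] | intermediate
6 | phosphorus ylide, {[3-(benzyloxy)-4-methoxyphenyl]methylidene}triphenylphosphorane (not isolated) | COc1ccc(C=P(c2ccccc2)(c2ccccc2)c2ccccc2)cc1OCc1ccccc1 | intermediate
7 | 2-(benzyloxy)-4-{2-[2-(3-bromophenoxy)-5-methoxyphenyl]ethenyl}-1-methoxybenzene (E/Z mixture) | COc1ccc(Oc2cccc(Br)c2)c(C=Cc2ccc(OC)c(OCc3ccccc3)c2)c1 | intermediate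
8 | 1-(4-fluorophenyl)ethan-1-one | CC(=O)c1ccc(F)cc1 | starting material
9 | 2-{3-[2-{2-[3-(benzyloxy)-4-methoxyphenyl]ethenyl}-4-methoxyphenoxy]phenyl}-1-(4-fluorophenyl)ethan-1-one (E/Z mixture) | COc1ccc(Oc2cccc(CC(=O)c3ccc(F)cc3)c2)c(C=Cc2ccc(OC)c(OCc3ccccc3)c2)c1 | intermediate
10 | 1-(4-fluorophenyl)-2-{3-[2-{2-(3-hydroxy-4-methoxyphenyl)ethyl}-4-methoxyphenoxy]phenyl}ethan-1-one | COc1ccc(Oc2cccc(CC(=O)c3ccc(F)cc3)c2)c(CCc2ccc(OC)c(O)c2)c1 | intermediate
11 | di-O-methyl oxo-dihydroptychantol A (macrocyclic ketone, C=O on the bridge carbon bonded to ring C) | COc1ccc2c(c1)CCc1ccc(OC)c(c1)Oc1ccc(cc1)C(=O)Cc1cccc(c1)O2 | intermediate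
12 | dihydroptychantol A di-O-methyl ether | COc1ccc2c(c1)CCc1ccc(OC)c(c1)Oc1ccc(cc1)CCc1cccc(c1)O2 | intermediate
13 | dihydroptychantol A | Oc1ccc2c(c1)CCc1ccc(O)c(c1)Oc1ccc(cc1)CCc1cccc(c1)O2 | target

**Step count and risks**

Total step count: 8. Longest linear sequence: 7 steps (steps 1, 3, 4, 5, 6, 7, 8; step 2 prepares the side fragment).

Steps most likely to fail:

1. Step 6 (macrocyclisation). Oligomerisation may outrun ring closure, or deprotonation of the deoxybenzoin CH2 may consume the base and switch off the activation so that fluoride is not displaced. The fallback is an oxidative C–O coupling at the bibenzyl oxidation level, without an activating group, and sets out from 7. Sonogashira coupling of 7 with 4-ethynylphenylboronic acid pinacol ester (PdCl2(PPh3)2, CuI, Et3N, THF, 60 °C) should give the diarylalkyne pinacol boronate F1. Hydrogenation (H2, Pd/C, EtOAc) should saturate alkyne and alkene and remove the benzyl group to give the seco phenol pinacol boronate F2. NaIO4/NH4OAc in aqueous acetone should release the seco phenol boronic acid F3. A Chan–Lam–Evans macrocyclisation (Cu(OAc)2, pyridine, 4 Å MS, air, CH2Cl2, 1 mM) should then close the same diaryl ether and give 12 directly. The route is rejoined at 12; steps 6 and 7 are bypassed.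

2. Step 5 (hydrogenation). The benzylic ketone may be over-reduced to the carbinol or methylene before debenzylation is complete, which would remove the activation needed in step 6. The fallback avoids H2/Pd in the presence of the ketone and sets out from 7. Diimide reduction of 7 (TsNHNH2, NaOAc, THF/H2O, reflux) should give the bibenzyl bromide F4. α-Arylation of 8 with F4 under the conditions of step 4 should give the benzyl-protected seco ketone F5. Debenzylation with BCl3 and pentamethylbenzene (CH2Cl2, −78 °C) should then give 10, where the route is rejoined.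

3. Step 7 (deoxygenation). The benzylic cation may be trapped transannularly by the electron-rich rings A or B (Friedel–Crafts alkylation) faster than by the silane. The fallback replaces the cationic by an anionic deoxygenation and sets out from 11. Condensation with hydrazine hydrate (diethylene glycol, 130 °C) should give the macrocyclic hydrazone F6 (C=N geometry not defined). KOH at 200 °C (Wolff–Kishner reduction, Huang-Minlon procedure) should then give 12, where the route is rejoined.

**Further compounds**

F1 | step 6 | 2-(benzyloxy)-1-methoxy-4-{2-[5-methoxy-2-(3-{[4-(4,4,5,5-tetramethyl-1,3,2-dioxaborolan-2-yl)phenyl]ethynyl}phenoxy)phenyl]ethenyl}benzene (E/Z mixture) | COc1ccc(Oc2cccc(C#Cc3ccc(B4OC(C)(C)C(C)(C)O4)cc3)c2)c(C=Cc2ccc(OC)c(OCc3ccccc3)c2)c1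
F2 | step 6 | 2-methoxy-5-{2-[5-methoxy-2-(3-{2-[4-(4,4,5,5-tetramethyl-1,3,2-dioxaborolan-2-yl)phenyl]ethyl}phenoxy)phenyl]ethyl}phenol | COc1ccc(Oc2cccc(CCc3ccc(B4OC(C)(C)C(C)(C)O4)cc3)c2)c(CCc2ccc(OC)c(O)c2)c1
F3 | step 6 | {4-[2-(3-{2-[2-(3-hydroxy-4-methoxyphenyl)ethyl]-4-methoxyphenoxy}phenyl)ethyl]phenyl}boronic acid | COc1ccc(Oc2cccc(CCc3ccc(B(O)O)cc3)c2)c(CCc2ccc(OC)c(O)c2)c1
F4 | step 5 | 2-(benzyloxy)-4-{2-[2-(3-bromophenoxy)-5-methoxyphenyl]ethyl}-1-methoxybenzene | COc1ccc(Oc2cccc(Br)c2)c(CCc2ccc(OC)c(OCc3ccccc3)c2)c1
F5 | step 5 | 2-{3-[2-{2-[3-(benzyloxy)-4-methoxyphenyl]ethyl}-4-methoxyphenoxy]phenyl}-1-(4-fluorophenyl)ethan-1-one | COc1ccc(Oc2cccc(CC(=O)c3ccc(F)cc3)c2)c(CCc2ccc(OC)c(OCc3ccccc3)c2)c1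
F6 | step 7 | hydrazone of di-O-methyl oxo-dihydroptychantol A | COc1ccc2c(c1)CCc1ccc(OC)c(c1)Oc1ccc(cc1)C(=NN)Cc1cccc(c1)O2
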